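**Retrosynthetic overview**
1. Target ⇒ diol with a terminal alkyne: the (E)-3-methyl-2-enoic acid comes from methylalumination/CO2 of the alkyne, and the two acetates go on last.
2. C9–H and the C7=C8 bond ⇒ allylic-diazene (reductive 1,3-) transposition of a 7-ol, whose enone arises from 1,2-addition of the side chain to a C9 ketone and oxidative 1,3-transposition.
3. cis-2,3-Diol ⇒ substrate-controlled OsO4 addition to a ring A C2=C3 alkene, anti to the C10 methyl.
4. Key step: ring A is closed last by a 6-exo reductive Heck reaction of a Z-alkenyl chloride onto a carvone isopropenyl group, forming C3–C4, the gem-dimethyl C4 and C2=C3 at once.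
5. Ring B is (S)-carvone itself (C5, the C8 methyl, latent C7=C8), with C10 set by two α'-alkylations; ring order is B (chiral pool) then A, so no polyene cyclisation or preformed decalin is used.

Assumption: geometrically pure (Z)-1,3-dichloropropene is bought; labdane numbering (C1–C20) is used in the explanations. The route is designed on paper and has not been run.

Step 1
Reactants: 1 (S)-(+)-carvone
Product: 3 (5S,6R)-2,6-dimethyl-5-(prop-1-en-2-yl)cyclohex-2-en-1-one, via lithium dienolate 2 (not isolated)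
Conditions: LiN(i-Pr)2, THF, −78 °C; MeI, −78 to 0 °C
Reagents that add atoms: iodomethane (SMILES CI)
Why: Kinetic α'-deprotonation of the enone gives the cross-conjugated dienolate, which is C-methylated (enolate alkylation) mainly anti to the neighbouring isopropenyl group; the new centre is flattened again in step 2, so its configuration does not matter, while the carvone stereocentre (future C5) is untouched.

Step 2
Reactants: 3 (5S,6R)-2,6-dimethyl-5-(prop-1-en-2-yl)cyclohex-2-en-1-one; 4 (Z)-1,3-dichloroprop-1-ene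
Product: 6 (5R,6R)-6-[(2Z)-3-chloroprop-2-en-1-yl]-2,6-dimethyl-5-(prop-1-en-2-yl)cyclohex-2-en-1-one, via lithium enolate 5 (not isolated)
Conditions: LiN(i-Pr)2, THF, −78 to −10 °C; 4, DMPU, −78 °C to rt
Reagents that add atoms: none
Why: A second α'-enolisation makes the carbon planar and the allylic chloride of 4 then reacts by SN2 enolate alkylation on the face opposite the adjacent isopropenyl group, which sets the quaternary carbon (future C10) with methyl cis and the chloroallyl arm trans to isopropenyl, the Z-alkenyl chloride being inert to these conditions.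

Step 3
Reactants: 6 (5R,6R)-6-[(2Z)-3-chloroprop-2-en-1-yl]-2,6-dimethyl-5-(prop-1-en-2-yl)cyclohex-2-en-1-one
Product: 7 (4aR,8aR)-2,5,5,8a-tetramethyl-4a,5,8,8a-tetrahydronaphthalen-1(4H)-one
Conditions: Pd(OAc)2 (10 mol %), P(t-Bu)3·HBF4 (20 mol %), HCO2Na (3 equiv), Et4NCl, DMF, 90 °C
Reagents that add atoms: none
Why: Intramolecular reductive Heck reaction in which zerovalent palladium carrying P(t-Bu)3 inserts into the alkenyl C–Cl bond, 6-exo carbopalladation of the isopropenyl group creates the quaternary C4, and the resulting alkylpalladium, which has no β-hydrogen, is reduced by formate so that the former methylene becomes the second methyl; the trans ring fusion follows from the trans arms fixed in step 2 and the Z-alkene is retained as the ring A C2=C3 bond.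

Step 4
Reactants: 7 (4aR,8aR)-2,5,5,8a-tetramethyl-4a,5,8,8a-tetrahydronaphthalen-1(4H)-one; 8 (4-bromobut-1-yn-1-yl)trimethylsilane
Product: 10 (1R,4aR,8aR)-2,5,5,8a-tetramethyl-1-[4-(trimethylsilyl)but-3-yn-1-yl]-1,4,4a,5,8,8a-hexahydronaphthalen-1-ol, via Grignard reagent 9 (not isolated)
Conditions: 8, Mg, THF, 40 °C; CeCl3, THF, −78 °C, then 7, −78 to 0 °C; aq NH4Cl
Reagents that add atoms: none
Why: CeCl3-promoted Grignard 1,2-addition to the hindered, enolisable enone carbonyl (the cerium salt suppresses enolisation and conjugate addition), expected mainly from the face opposite the C10 methyl; either C9 epimer is usable because this carbon becomes sp2 in step 5.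

Step 5
Reactants: 10 (1R,4aR,8aR)-2,5,5,8a-tetramethyl-1-[4-(trimethylsilyl)but-3-yn-1-yl]-1,4,4a,5,8,8a-hexahydronaphthalen-1-ol
Product: 13 (4aR,8aR)-3,4a,8,8-tetramethyl-4-[4-(trimethylsilyl)but-3-yn-1-yl]-4a,5,8,8a-tetrahydronaphthalen-2(1H)-one, via tertiary chlorochromate ester 11 (not isolated), via transposed chlorochromate ester 12 (not isolated)
Conditions: pyridinium chlorochromate (C5H5NH)[CrO3Cl] (3 equiv), SiO2, CH2Cl2, rt
Reagents that add atoms: pyridinium chlorochromate (SMILES [O-][Cr](=O)(=O)Cl.c1cc[nH+]cc1)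
Why: Dauben–Babler oxidative 1,3-transposition in which the tertiary allylic chromate ester undergoes a [3,3] shift to the secondary C7 ester that is then oxidised by hexavalent chromium, moving the oxygen to C7 and leaving the side chain on the now tetrasubstituted C8=C9 alkene; the isolated ring A alkene and the silylalkyne are inert.

Step 6
Reactants: 13 (4aR,8aR)-3,4a,8,8-tetramethyl-4-[4-(trimethylsilyl)but-3-yn-1-yl]-4a,5,8,8a-tetrahydronaphthalen-2(1H)-one
Product: 14 (4aR,6S,7R,8aS)-6,7-dihydroxy-3,4a,8,8-tetramethyl-4-[4-(trimethylsilyl)but-3-yn-1-yl]-4a,5,6,7,8,8a-hexahydronaphthalen-2(1H)-one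
Conditions: OsO4 (5 mol %), NMO (1.5 equiv), acetone/H2O, rt
Reagents that add atoms: osmium tetroxide (SMILES O=[Os](=O)(=O)=O); N-methylmorpholine N-oxide (SMILES C[N+]1([O-])CCOCC1); water (SMILES O)
Why: Upjohn syn-dihydroxylation of the only electron-rich alkene (the conjugated tetrasubstituted enone and the alkyne do not react) from the face opposite the axial C10 and C4 methyl groups, as for 5α-steroid 2-enes, giving the 2,3-cis-diol with C2–O equatorial and C3–O axial (labdane 2S,3R).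

Step 7
Reactants: 14 (4aR,6S,7R,8aS)-6,7-dihydroxy-3,4a,8,8-tetramethyl-4-[4-(trimethylsilyl)but-3-yn-1-yl]-4a,5,6,7,8,8a-hexahydronaphthalen-2(1H)-one
Product: 15 (2R,3S,4aR,8aS)-1,1,4a,6-tetramethyl-7-oxo-5-[4-(trimethylsilyl)but-3-yn-1-yl]-1,2,3,4,4a,7,8,8a-octahydronaphthalene-2,3-diyl diacetate
Conditions: Ac2O, pyridine, DMAP, 40 °C
Reagents that add atoms: acetic anhydride (SMILES CC(=O)OC(C)=O)
Why: DMAP-catalysed acylation caps both hydroxyls, including the axial neopentyl C3–OH, so that only the C7 alcohol made in step 8 can enter the Mitsunobu reaction of step 9.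

Step 8
Reactants: 15 (2R,3S,4aR,8aS)-1,1,4a,6-tetramethyl-7-oxo-5-[4-(trimethylsilyl)but-3-yn-1-yl]-1,2,3,4,4a,7,8,8a-octahydronaphthalene-2,3-diyl diacetate
Product: 16 (2R,3S,4aR,7R,8aS)-7-hydroxy-1,1,4a,6-tetramethyl-5-[4-(trimethylsilyl)but-3-yn-1-yl]-1,2,3,4,4a,7,8,8a-octahydronaphthalene-2,3-diyl diacetate
Conditions: NaBH4, CeCl3·7H2O, MeOH, −40 °C
Reagents that add atoms: none
Why: Luche 1,2-reduction in which hydride attacks the enone carbonyl axially from the face opposite the angular C10 methyl (as in 5α-steroid 1-en-3-ones), giving the pseudo-equatorial 7-alcohol cis to that methyl without touching the acetates.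

Step 9
Reactants: 16 (2R,3S,4aR,7R,8aS)-7-hydroxy-1,1,4a,6-tetramethyl-5-[4-(trimethylsilyl)but-3-yn-1-yl]-1,2,3,4,4a,7,8,8a-octahydronaphthalene-2,3-diyl diacetate
Product: 19 (2R,3S,4aS,5R,8aS)-1,1,4a,6-tetramethyl-5-[4-(trimethylsilyl)but-3-yn-1-yl]-1,2,3,4,4a,5,8,8a-octahydronaphthalene-2,3-diyl diacetate, via sulfonylhydrazine 17 (not isolated), via allylic diazene 18 (not isolated)
Conditions: 2-nitrobenzenesulfonohydrazide (NBSH), PPh3, DEAD, N-methylmorpholine, −30 °C; then rt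
Reagents that add atoms: none
Why: Myers reductive allylic transposition in which Mitsunobu displacement by NBSH inverts C7, loss of 2-nitrobenzenesulfinic acid gives the monoalkyl diazene, and its retro-ene loss of N2 delivers hydrogen suprafacially to C9 on the face opposite the C10 methyl, which sets C9 (labdane 9R, side chain equatorial and cis to the C10 methyl) and places the double bond at C7=C8.

Step 10
Reactants: 19 (2R,3S,4aS,5R,8aS)-1,1,4a,6-tetramethyl-5-[4-(trimethylsilyl)but-3-yn-1-yl]-1,2,3,4,4a,5,8,8a-octahydronaphthalene-2,3-diyl diacetate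
Product: 20 (2R,3S,4aS,5R,8aS)-5-(but-3-yn-1-yl)-1,1,4a,6-tetramethyl-1,2,3,4,4a,5,8,8a-octahydronaphthalene-2,3-diol
Conditions: K2CO3, MeOH, 40 °C
Reagents that add atoms: none
Why: Base-catalysed methanolysis (transesterification of both acetates and protodesilylation of the alkynylsilane) unmasks the diol and the terminal alkyne in one operation without affecting any stereocentre.

Step 11
Reactants: 20 (2R,3S,4aS,5R,8aS)-5-(but-3-yn-1-yl)-1,1,4a,6-tetramethyl-1,2,3,4,4a,5,8,8a-octahydronaphthalene-2,3-diol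
Product: 23 (2E)-5-[(1R,4aS,6R,7S,8aS)-6,7-dihydroxy-2,5,5,8a-tetramethyl-1,4,4a,5,6,7,8,8a-octahydronaphthalen-1-yl]-3-methylpent-2-enoic acid, via alkenylalane 21 (not isolated), via lithium alkenylalanate 22 (not isolated)
Conditions: Me3Al (5 equiv), (C5H5)2ZrCl2 (0.5 equiv), CH2Cl2, 0 °C to rt; evaporate; n-BuLi, THF/hexane, −78 °C; CO2; aq HCl
Reagents that add atoms: trimethylaluminium (SMILES C[Al](C)C); carbon dioxide (SMILES O=C=O)
Why: Negishi zirconium-catalysed carboalumination in which, after the hydroxyls are capped as aluminium alkoxides, methyl and aluminium add syn across the terminal alkyne with methyl on the internal carbon, and the alkenyl–aluminium bond of the derived ate complex is carboxylated by CO2 with retention, so only the 13E acid forms and the trisubstituted ring alkene is untouched.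

Step 12
Reactants: 23 (2E)-5-[(1R,4aS,6R,7S,8aS)-6,7-dihydroxy-2,5,5,8a-tetramethyl-1,4,4a,5,6,7,8,8a-octahydronaphthalen-1-yl]-3-methylpent-2-enoic acid
Product: 25 (2E)-5-[(1R,4aS,6R,7S,8aS)-6,7-bis(acetyloxy)-2,5,5,8a-tetramethyl-1,4,4a,5,6,7,8,8a-octahydronaphthalen-1-yl]-3-methylpent-2-enoic acid, via mixed anhydride 24 (not isolated)
Conditions: Ac2O, pyridine, DMAP, rt; then H2O, THF, rt
Reagents that add atoms: acetic anhydride (SMILES CC(=O)OC(C)=O)
Why: DMAP-catalysed acylation esterifies both hydroxyls while the carboxylic acid is only transiently converted into the mixed anhydride, which is hydrolysed selectively on aqueous work-up because the anhydride linkage is far more labile than the alkyl acetates, giving the target.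

**Compound list**
1 | (S)-(+)-carvone, (5S)-2-methyl-5-(prop-1-en-2-yl)cyclohex-2-en-1-one | CC1=CC[C@@H](CC1=O)C(C)=C | starting material
2 | lithium (3S)-6-methyl-3-(prop-1-en-2-yl)cyclohexa-1,5-dien-1-olate | CC1=CC[C@H](C(C)=C)C=C1O[Li] | intermediate
3 | (5S,6R)-2,6-dimethyl-5-(prop-1-en-2-yl)cyclohex-2-en-1-one (major trans epimer) | C[C@H]1C(=O)C(C)=CC[C@@H]1C(C)=C | intermediate
4 | (Z)-1,3-dichloroprop-1-ene | Cl/C=C\CCl | starting material
5 | lithium (3R)-2,6-dimethyl-3-(prop-1-en-2-yl)cyclohexa-1,5-dien-1-olate | CC1=C(O[Li])C(C)=CC[C@@H]1C(C)=C | intermediate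
6 | (5R,6R)-6-[(2Z)-3-chloroprop-2-en-1-yl]-2,6-dimethyl-5-(prop-1-en-2-yl)cyclohex-2-en-1-one | Cl/C=C\C[C@@]1(C)C(=O)C(C)=CC[C@@H]1C(C)=C | intermediate
7 | (4aR,8aR)-2,5,5,8a-tetramethyl-4a,5,8,8a-tetrahydronaphthalen-1(4H)-one | C=1C[C@@]2(C)C(=O)C(C)=CC[C@@H]2C(C)(C)C=1 | intermediate
8 | (4-bromobut-1-yn-1-yl)trimethylsilane | C[Si](C)(C)C#CCCBr | starting material
9 | [4-(trimethylsilyl)but-3-yn-1-yl]magnesium bromide | C[Si](C)(C)C#CCC[Mg]Br | intermediate
10 | (1R,4aR,8aR)-2,5,5,8a-tetramethyl-1-[4-(trimethylsilyl)but-3-yn-1-yl]-1,4,4a,5,8,8a-hexahydronaphthalen-1-ol (major C1 epimer) | C=1C[C@@]2(C)[C@@](O)(CCC#C[Si](C)(C)C)C(C)=CC[C@@H]2C(C)(C)C=1 | intermediate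
11 | (1R,4aR,8aR)-2,5,5,8a-tetramethyl-1-[4-(trimethylsilyl)but-3-yn-1-yl]-1,4,4a,5,8,8a-hexahydronaphthalen-1-yl chlorochromate | C=1C[C@@]2(C)[C@@](O[Cr](=O)(=O)Cl)(CCC#C[Si](C)(C)C)C(C)=CC[C@@H]2C(C)(C)C=1 | intermediate
12 | (2R,4aR,8aR)-3,4a,8,8-tetramethyl-4-[4-(trimethylsilyl)but-3-yn-1-yl]-1,2,4a,5,8,8a-hexahydronaphthalen-2-yl chlorochromate | C=1C[C@@]2(C)C(CCC#C[Si](C)(C)C)=C(C)[C@H](O[Cr](=O)(=O)Cl)C[C@@H]2C(C)(C)C=1 | intermediate
13 | (4aR,8aR)-3,4a,8,8-tetramethyl-4-[4-(trimethylsilyl)but-3-yn-1-yl]-4a,5,8,8a-tetrahydronaphthalen-2(1H)-one | C=1C[C@@]2(C)C(CCC#C[Si](C)(C)C)=C(C)C(=O)C[C@@H]2C(C)(C)C=1 | intermediate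
14 | (4aR,6S,7R,8aS)-6,7-dihydroxy-3,4a,8,8-tetramethyl-4-[4-(trimethylsilyl)but-3-yn-1-yl]-4a,5,6,7,8,8a-hexahydronaphthalen-2(1H)-one | O[C@H]1C[C@@]2(C)C(CCC#C[Si](C)(C)C)=C(C)C(=O)C[C@@H]2C(C)(C)[C@H]1O | intermediate
15 | (2R,3S,4aR,8aS)-1,1,4a,6-tetramethyl-7-oxo-5-[4-(trimethylsilyl)but-3-yn-1-yl]-1,2,3,4,4a,7,8,8a-octahydronaphthalene-2,3-diyl diacetate | CC(=O)O[C@H]1C[C@@]2(C)C(CCC#C[Si](C)(C)C)=C(C)C(=O)C[C@@H]2C(C)(C)[C@H]1OC(C)=O | intermediate
16 | (2R,3S,4aR,7R,8aS)-7-hydroxy-1,1,4a,6-tetramethyl-5-[4-(trimethylsilyl)but-3-yn-1-yl]-1,2,3,4,4a,7,8,8a-octahydronaphthalene-2,3-diyl diacetate | CC(=O)O[C@H]1C[C@@]2(C)C(CCC#C[Si](C)(C)C)=C(C)[C@H](O)C[C@@H]2C(C)(C)[C@H]1OC(C)=O | intermediate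
17 | (2R,3S,4aR,7S,8aS)-1,1,4a,6-tetramethyl-7-[1-(2-nitrobenzenesulfonyl)hydrazin-1-yl]-5-[4-(trimethylsilyl)but-3-yn-1-yl]-1,2,3,4,4a,7,8,8a-octahydronaphthalene-2,3-diyl diacetate | CC(=O)O[C@H]1C[C@@]2(C)C(CCC#C[Si](C)(C)C)=C(C)[C@@H](N(N)S(=O)(=O)c3ccccc3[N+](=O)[O-])C[C@@H]2C(C)(C)[C@H]1OC(C)=O | intermediate
18 | (2R,3S,4aR,7S,8aS)-7-diazenyl-1,1,4a,6-tetramethyl-5-[4-(trimethylsilyl)but-3-yn-1-yl]-1,2,3,4,4a,7,8,8a-octahydronaphthalene-2,3-diyl diacetate | CC(=O)O[C@H]1C[C@@]2(C)C(CCC#C[Si](C)(C)C)=C(C)[C@@H](N=N)C[C@@H]2C(C)(C)[C@H]1OC(C)=O | intermediate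
19 | (2R,3S,4aS,5R,8aS)-1,1,4a,6-tetramethyl-5-[4-(trimethylsilyl)but-3-yn-1-yl]-1,2,3,4,4a,5,8,8a-octahydronaphthalene-2,3-diyl diacetate | CC(=O)O[C@H]1C[C@@]2(C)[C@H](CCC#C[Si](C)(C)C)C(C)=CC[C@@H]2C(C)(C)[C@H]1OC(C)=O | intermediate
20 | (2R,3S,4aS,5R,8aS)-5-(but-3-yn-1-yl)-1,1,4a,6-tetramethyl-1,2,3,4,4a,5,8,8a-octahydronaphthalene-2,3-diol | O[C@H]1C[C@@]2(C)[C@H](CCC#C)C(C)=CC[C@@H]2C(C)(C)[C@H]1O | intermediate
21 | dimethyl[(1E)-2-methyl-4-{(1R,4aS,6R,7S,8aS)-6,7-bis[(dimethylalumanyl)oxy]-2,5,5,8a-tetramethyl-1,4,4a,5,6,7,8,8a-octahydronaphthalen-1-yl}but-1-en-1-yl]alumane | C[Al](C)O[C@H]1C[C@@]2(C)[C@H](CC/C(C)=C/[Al](C)C)C(C)=CC[C@@H]2C(C)(C)[C@H]1O[Al](C)C | intermediate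
22 | lithium butyl(dimethyl)[(1E)-alkenyl]alanate derived from 21 (same skeleton, ate complex at the alkenyl aluminium) | [Li+].C[Al](C)O[C@H]1C[C@@]2(C)[C@H](CC/C(C)=C/[Al-](C)(C)CCCC)C(C)=CC[C@@H]2C(C)(C)[C@H]1O[Al](C)C | intermediate
23 | (2E)-5-[(1R,4aS,6R,7S,8aS)-6,7-dihydroxy-2,5,5,8a-tetramethyl-1,4,4a,5,6,7,8,8a-octahydronaphthalen-1-yl]-3-methylpent-2-enoic acid | O[C@H]1C[C@@]2(C)[C@H](CC/C(C)=C/C(=O)O)C(C)=CC[C@@H]2C(C)(C)[C@H]1O | intermediate
24 | acetic (2E)-5-[(1R,4aS,6R,7S,8aS)-6,7-bis(acetyloxy)-2,5,5,8a-tetramethyl-1,4,4a,5,6,7,8,8a-octahydronaphthalen-1-yl]-3-methylpent-2-enoic anhydride | CC(=O)O[C@H]1C[C@@]2(C)[C@H](CC/C(C)=C/C(=O)OC(C)=O)C(C)=CC[C@@H]2C(C)(C)[C@H]1OC(C)=O | intermediate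
25 | CNP0321684.1, (2E)-5-[(1R,4aS,6R,7S,8aS)-6,7-bis(acetyloxy)-2,5,5,8a-tetramethyl-1,4,4a,5,6,7,8,8a-octahydronaphthalen-1-yl]-3-methylpent-2-enoic acid; labdane numbering (2S,3R,5S,9R,10S,13E) | CC(=O)O[C@H]1C[C@@]2(C)[C@H](CC/C(C)=C/C(=O)O)C(C)=CC[C@@H]2C(C)(C)[C@H]1OC(C)=O | target

**Totals**
Total step count: 12. Longest linear sequence: 12 steps, from 1 to 25.

**Three steps most likely to fail, each with a fallback**

Step 3 (reductive Heck closure of ring A). The risks are slow oxidative addition of the alkenyl chloride, direct hydrodechlorination, and 3-exo side reactions of the alkylpalladium before formate capture. The fallback sets out from 3 and comes back at 7, replacing the palladium insertion by a vinylsilane-terminated cation–olefin cyclisation. Commercial 3-(trimethylsilyl)prop-2-yn-1-ol is semi-hydrogenated (H2, Pd on CaCO3 poisoned with Pb(OAc)2, quinoline) to (2Z)-3-(trimethylsilyl)prop-2-en-1-ol F1. PBr3 converts this into [(1Z)-3-bromoprop-1-en-1-yl]trimethylsilane F2. Enolate 5, made from 3 as in step 2, is alkylated with F2 to give (5R,6R)-2,6-dimethyl-5-(prop-1-en-2-yl)-6-[(2Z)-3-(trimethylsilyl)prop-2-en-1-yl]cyclohex-2-en-1-one F3. Treating F3 with MsOH in CH2Cl2/HFIP at low temperature protonates the isopropenyl group; the tertiary cation is attacked by the silicon-bearing alkene carbon (6-membered ring, β-silyl cation), and loss of the silyl group leaves the C2=C3 alkene, giving 7.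

Step 9 (Mitsunobu/diazene transposition on a hindered allylic alcohol). The risks are a sluggish Mitsunobu step and ionisation of the allylic alcohol with loss of stereochemical fidelity. The fallback sets out from 16 and comes back at 19, using palladium-catalysed formate hydrogenolysis instead of the sigmatropic diazene route. Alcohol 16 is formylated (HCO2H, DCC, DMAP) to (2R,3S,4aR,7R,8aS)-7-(formyloxy)-1,1,4a,6-tetramethyl-5-[4-(trimethylsilyl)but-3-yn-1-yl]-1,2,3,4,4a,7,8,8a-octahydronaphthalene-2,3-diyl diacetate F4. With Pd(OAc)2 and P(n-Bu)3 in dioxane, zerovalent palladium ionises the formate with inversion, CO2 is lost, and hydride passes from palladium to the more substituted allyl terminus C9 on the face opposite the C10 methyl, giving 19 with the same stereochemical outcome.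

Step 11 (carboalumination/carboxylation on the free diol). The risks are incomplete carbometalation in the presence of the aluminium alkoxides and a low-yielding CO2 capture. The fallback sets out from 20 and comes back at 23, using carbonyl olefination instead of carbometalation. Gold-catalysed Markovnikov hydration of the alkyne ((Ph3P)AuCl, AgOTf, aqueous MeOH) gives 4-[(1R,4aS,6R,7S,8aS)-6,7-dihydroxy-2,5,5,8a-tetramethyl-1,4,4a,5,6,7,8,8a-octahydronaphthalen-1-yl]butan-2-one F5. Horner–Wadsworth–Emmons reaction with triethyl phosphonoacetate and NaH gives mainly ethyl (2E)-5-[(1R,4aS,6R,7S,8aS)-6,7-dihydroxy-2,5,5,8a-tetramethyl-1,4,4a,5,6,7,8,8a-octahydronaphthalen-1-yl]-3-methylpent-2-enoate F6; the minor Z isomer is removed by chromatography. LiOH in aqueous THF then gives 23.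

Further compounds
F1 | step 3 | (2Z)-3-(trimethylsilyl)prop-2-en-1-ol | C[Si](C)(C)/C=C\CO
F2 | step 3 | [(1Z)-3-bromoprop-1-en-1-yl]trimethylsilane | C[Si](C)(C)/C=C\CBr
F3 | step 3 | (5R,6R)-2,6-dimethyl-5-(prop-1-en-2-yl)-6-[(2Z)-3-(trimethylsilyl)prop-2-en-1-yl]cyclohex-2-en-1-one | C[Si](C)(C)/C=C\C[C@@]1(C)C(=O)C(C)=CC[C@@H]1C(C)=C
F4 | step 9 | (2R,3S,4aR,7R,8aS)-7-(formyloxy)-1,1,4a,6-tetramethyl-5-[4-(trimethylsilyl)but-3-yn-1-yl]-1,2,3,4,4a,7,8,8a-octahydronaphthalene-2,3-diyl diacetate | CC(=O)O[C@H]1C[C@@]2(C)C(CCC#C[Si](C)(C)C)=C(C)[C@H](OC=O)C[C@@H]2C(C)(C)[C@H]1OC(C)=O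
F5 | step 11 | 4-[(1R,4aS,6R,7S,8aS)-6,7-dihydroxy-2,5,5,8a-tetramethyl-1,4,4a,5,6,7,8,8a-octahydronaphthalen-1-yl]butan-2-one | O[C@H]1C[C@@]2(C)[C@H](CCC(C)=O)C(C)=CC[C@@H]2C(C)(C)[C@H]1O
F6 | step 11 | ethyl (2E)-5-[(1R,4aS,6R,7S,8aS)-6,7-dihydroxy-2,5,5,8a-tetramethyl-1,4,4a,5,6,7,8,8a-octahydronaphthalen-1-yl]-3-methylpent-2-enoate | O[C@H]1C[C@@]2(C)[C@H](CC/C(C)=C/C(=O)OCC)C(C)=CC[C@@H]2C(C)(C)[C@H]1O
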